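## Structural features

The target is a trans-2-aryl-3-methyl-2,3-dihydro-1-benzofuran. Benzene ring A is fused through C3a and C7a to the five-membered oxygen ring B (O1, C2, C3), and C2 carries the 3,4-dimethoxyphenyl ring C. Ring A bears a methoxy group at C7, next to the oxygen-bearing C7a, and an (E)-3-hydroxyprop-1-enyl chain at C5, para to O1. The only stereocentres are the adjacent C2 (S, benzylic and O-bearing) and C3 (S, benzylic, methyl-bearing), with aryl and methyl trans across ring B. The O1–C2 bond is a doubly activated benzylic ether that ionises in acid, which makes C2 correctable but endangers C3 if proton loss intervenes. The cinnamyl alcohol is sensitive to acid and ozone and must arrive late, and all three arenes are electron-rich. The real difficulty is the absolute configuration at C3, a tertiary benzylic C–H centre with no heteroatom to steer its construction; once C3 is fixed, the trans relationship lets C2 follow. The key step uses the fact that C3 is a benzylic CH(CH3) on C3a, the ring A carbon ortho to C7a–O: its C3–CH3 bond can be made by branch-selective attack of a methyl nucleophile on a cinnamyl bromide of ring A, and the vinyl group left behind is the latent C2.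

## Logic of the disconnections

**16 ⇒ 15.** The O–H of the allylic alcohol in 16 is traced back to the O–Si bond of 15. The cut is made there because the three-carbon chain is brought in as a stable alkenyl boron reagent whose oxygen is silylated. The gain is that no free allylic alcohol is present during the coupling. The forward step must cleave the silyl ether without acid, because the O1–C2 bond and the cinnamyl alcohol both ionise easily.

**15 ⇒ 13 + 14.** The C5–C(alkenyl) bond between ring A and the side chain is cut. The chain holds the only functionality that cannot survive ozonolysis or strong acid, so it is placed after both, and the bromine at C5 of 13 is a silent placeholder through every earlier step. The gain is that 13 has no alkene and no free alcohol, and the E geometry comes ready-made with 14. The forward coupling must retain that geometry on an electron-rich aryl bromide and leave C2 and C3 untouched.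

**13 ⇒ 12.** The O1–C2 bond is cut, together with the acetal on the C7a oxygen. C2 is attached to ring C with its two donor groups and so supports a cation, and closure through that cation gives the trans ring whatever the carbinol configuration. The gain is that C2 needs no control in any earlier step, so 12 carries stereochemical information only at the future C3. The demand is that capture by the C7a oxygen is faster than proton loss from C3, and that the oxygen protecting group leaves in the same acid.

**12 ⇒ 9 + 11 (11 ⇐ 10).** The bond from C2 to ring C is cut. This joins the two aryl halves at a carbonyl carbon, and ring C comes from 10 through 11. The gain is two fragments of similar size and a convergent union. The demand is that addition to 9 outruns enolisation, because the stereocentre of 9 is both benzylic and α to the carbonyl; diastereoselectivity is not needed.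

**9 ⇒ 7 (through 8).** The carbonyl carbon of 9 is traced to the internal alkene carbon of 7, so the forward step cleaves the terminal C=C by way of 8. A vinyl group is exactly what a branch-selective allylic substitution leaves next to its new stereocentre. The gain is that 7 is a robust, non-enolisable carrier of the C3 centre. The demand is a cold, neutral cleavage that is selective for the single alkene over the electron-rich ring, with 9 taken on unpurified.

**7 ⇒ 5 + 6.** The C3–CH3 bond is cut. In 5 the future C3 is the γ-terminus of an allylic bromide and can receive the methyl group of 6 with allylic transposition. The gain is that the one stereocentre needing reagent control arises from a flat, achiral alkene under catalyst control, without an auxiliary. The demand is branched over linear substitution, one alkene face, and no reaction at the aryl C–Br bond.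

**5 ⇒ 4.** The primary C–Br bond of 5 is traced, with 1,3-transposition, to the secondary C–O bond of 4. The conjugated primary bromide is the thermodynamic sink of the allylic system. The gain is one operation fewer than an olefination–reduction–bromination sequence. The demand is complete migration to the E bromide without acid damage to the acetal.

**4 ⇒ 2 + 3.** The bond between the carbinol carbon and the vinyl group is cut. This returns to an aldehyde and a two-carbon nucleophile, both simple. The demand is only chemoselective carbonyl addition in the presence of the aryl bromide.

**2 ⇒ 1.** The O–CH2 bond of the acetal is cut. The phenol must be masked against three organomagnesium steps and ozone, and the acetal is the group that later departs in the ring-closing acid. The forward alkylation must overcome a hindered, hydrogen-bonded phenol.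

## Other disconnections considered

**Alternative 1:** The cut removes both bonds that tie ring B to ring A, C3–C3a and O1–C7a, leaving methyl 4-iodo-3-methoxybenzoate A2 and the cis-epoxide (2R,3S)-2-(3,4-dimethoxyphenyl)-3-methyloxirane A3.
- **Forward key step:** a Catellani-type annulation with Pd(OAc)2, a phosphine, norbornene and Cs2CO3. Zerovalent palladium inserts into the C–I bond of A2 and norbornene relays the metal to the free ortho C–H. The palladacycle of divalent palladium opens A3 at the methyl-bearing carbon with inversion (C3–C3a). Norbornene is then extruded and the aryl–palladium alkoxide closes O1–C7a. The product would be methyl (2S,3S)-2-(3,4-dimethoxyphenyl)-7-methoxy-3-methyl-2,3-dihydro-1-benzofuran-5-carboxylate A1; inversion at C3 and retention at C2 turn the cis-epoxide into the trans ring.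
- **In favour:** ring B and the trans relationship arise in one stereospecific step from two simple pieces. The phenol oxygen needs no protecting group, and the methoxy group of A2 blocks the second ortho position. No cation at C2 and no enolisable aldehyde ever appear. On convergence and on the safety of C3 this plan is the better one.
- **Against:** the annulation is established mainly for terminal epoxides. A3 would have to open at a secondary carbon in preference to its much more labile, donor-activated benzylic C–O bond, and it could isomerise to a ketone under the conditions. A3 also rests on an asymmetric epoxidation of a Z-configured styrene and is an acid-sensitive epoxide. The ester of A1 costs three operations (reduction, olefination, reduction) where the bromide of the chosen plan costs two.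
- **Comparison:** step economy is about equal, and both plans take the absolute configuration from a catalytic asymmetric reaction, so they are equal there. The chosen plan is preferred because its key step has close precedent for the substrate class, whereas the regiochemistry of opening A3 is open.

**Alternative 2:** The cut runs through C2–C3 and O1–C2, so C2 with ring C becomes a one-carbon unit added to a four-atom ortho-quinone methide of ring A.
- **Forward key step:** Cs2CO3 would eliminate sulfinate from 4-bromo-2-methoxy-6-[1-(4-methylphenyl)sulfonylethyl]phenol A5 to give the ethylidene quinone methide. It would also deprotonate the chiral salt 1-[(3,4-dimethoxyphenyl)methyl]-trans-2,5-dimethylthiolan-1-ium bromide A6 to its benzylide. A6 is used as one antipode; which antipode serves the 2S,3S series would have to be established. Conjugate addition of the ylide carbon to the methide carbon forms C2–C3, and the phenoxide then displaces the sulfide at C2 with inversion (5-exo-tet) to form O1–C2. The product, (2S,3S)-5-bromo-2-(3,4-dimethoxyphenyl)-7-methoxy-3-methyl-2,3-dihydro-1-benzofuran A4, is identical with 13.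
- **In favour:** A4 would be reached in about three steps from 1 and then takes the same two-step endgame, so this plan is clearly better in step economy. The conditions are basic throughout, with no cation at C2 and no α-aryl aldehyde, which is better for the integrity of C3 once formed. Trans selectivity from an anti betaine closing by SN2 is the equal of the chosen plan.
- **Against:** both stereocentres must be set at once by a stoichiometric chiral sulfide that is remote from C3. A semi-stabilised, electron-rich benzylide adds less predictably than the stabilised ylides on which most asymmetric precedent rests. The quinone methide carries a methyl group and can tautomerise to a 2-vinylphenol or oligomerise before the ylide arrives.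
- **Comparison:** the chosen plan separates the two problems, setting C3 by a precedented catalytic reaction and C2 by thermodynamics. That is judged more dependable than staking both centres on one reagent-controlled event, at the price of about four more steps.

**Alternative 3:** The C3–C3a bond is traced to a 1,2-shift of the ring A carbon in a flavanone, (2S)-6-bromo-2-(3,4-dimethoxyphenyl)-8-methoxy-2,3-dihydrochromen-4-one A8, whose pyranone ring is contracted to ring B.
- **Forward key step:** PhI(OAc)2 and H2SO4 in trimethyl orthoformate would convert the ketone of A8 into its enol ether. Trivalent iodine adds to C3 on the face away from the C2 aryl group. Loss of iodobenzene is accompanied by migration of the ring A carbon from C4 to C3, and C4 ends as the ester of methyl (2S,3S)-5-bromo-2-(3,4-dimethoxyphenyl)-7-methoxy-2,3-dihydro-1-benzofuran-3-carboxylate A7.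
- **In favour:** enantioenriched flavanones are accessible by well-developed catalytic methods and the reagents are cheap. C2 is in place first and relays its configuration to C3, so the trans relationship is a kinetic consequence and no racemisation-prone aldehyde is involved; on that point the plan is equal or better. The C5 bromide for the same endgame is already present.
- **Against:** C3 arrives as an ester, and three further operations (reduction, sulfonylation, hydride displacement) are needed to reach the methyl group of 13. The donor-rich ring C is itself a good migrating group and could compete through a 2,3-shift or promote dehydrogenation. Strong acid can open A8 by a retro-oxa-Michael reaction and so erode C2, the only source of chirality.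
- **Comparison:** on structure it maps the trans-2-aryl pattern as directly as the chosen plan, and it is equal in using catalysis for the absolute configuration. It is clearly longer (about eleven or twelve steps against nine), and which aryl group migrates is a chemoselectivity not secured by the substrate, whereas the chosen key step has its selectivities set by the catalyst.

Key step: step 4

## Remarks before the steps

- **Assumption:** the sense of induction of the CuBr·SMe2/Taniaphos catalyst on 5 is taken to be the same as on unsubstituted cinnamyl bromide, which leads to the (S,S) ligand; should the first run give the antipode of 7, the (R,R) ligand is used and nothing else changes.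
- **Descriptor bookkeeping:** the methyl-bearing carbon is R in 7 but S in 8, 9, 12, 13, 15 and 16 although no bond to it is touched after step 4. The CIP rank of its neighbour rises above that of ring A once the vinyl group becomes an O-bearing carbon.
- **Design of 5:** the MOM acetal is kept because it survives organomagnesium reagents and ozone and leaves in the acid that closes ring B. The C5 bromine is kept because it is inert until the final coupling. The bromide 5 is reached by allylic transposition from 4, one operation fewer than olefination, reduction and bromination.

## Route

Step 1
Reactants: 1 5-bromo-2-hydroxy-3-methoxybenzaldehyde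
Product: 2 5-bromo-3-methoxy-2-(methoxymethoxy)benzaldehyde
Conditions: MOMCl (1.3 equiv), K2CO3 (2 equiv), DMF, 0 °C → rt
Reagents that add atoms: chloromethyl methyl ether (MOMCl), COCCl
Why: Williamson-type O-alkylation: the acidic, hydrogen-bonded phenol is deprotonated by K2CO3 and the phenoxide displaces chloride from MOMCl. The acetal masks the phenol through the organomagnesium steps and ozonolysis and is lost later in the acid that closes ring B.

Step 2
Reactants: 2 5-bromo-3-methoxy-2-(methoxymethoxy)benzaldehyde; 3 vinylmagnesium bromide
Product: 4 (1RS)-1-[5-bromo-3-methoxy-2-(methoxymethoxy)phenyl]prop-2-en-1-ol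
Conditions: 3 (1 M in THF, 1.2 equiv), THF, −78 → 0 °C; aq NH4Cl
Reagents that add atoms: none
Why: Grignard 1,2-addition to the aldehyde; the aryl bromide does not exchange with 3 at this temperature and the acetal is inert. The carbinol centre is racemic and is erased in step 3.

Step 3
Reactants: 4 (1RS)-1-[5-bromo-3-methoxy-2-(methoxymethoxy)phenyl]prop-2-en-1-ol
Product: 5 5-bromo-1-[(E)-3-bromoprop-1-enyl]-3-methoxy-2-(methoxymethoxy)benzene
Conditions: PBr3 (0.4 equiv), Et2O, −20 → 0 °C; aq NaHCO3
Reagents that add atoms: phosphorus tribromide, BrP(Br)Br
Why: Allylic bromination with 1,3-transposition (SN2′ or ion-pair pathway): the dibromophosphite of the benzylic allylic alcohol is displaced by bromide at the terminal carbon, and any secondary bromide equilibrates through the allyl cation–bromide pair to the conjugated primary bromide, whose E geometry is the thermodynamic one. Ether as solvent, substoichiometric PBr3, low temperature and a bicarbonate quench are chosen to keep the MOM acetal intact.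

Step 4
Reactants: 5 5-bromo-1-[(E)-3-bromoprop-1-enyl]-3-methoxy-2-(methoxymethoxy)benzene; 6 methylmagnesium bromide
Product: 7 5-bromo-1-[(2R)-but-3-en-2-yl]-3-methoxy-2-(methoxymethoxy)benzene
Conditions: CuBr·SMe2 (5 mol%), (S,S)-Taniaphos (6 mol%), CH2Cl2, −75 °C; 6 (3 M in Et2O, 1.3 equiv) added slowly; MeOH quench
Reagents that add atoms: none
Why: This is a CuBr·SMe2/Taniaphos-catalysed asymmetric allylic alkylation (SN2′) of a cinnamyl bromide with a Grignard reagent, a known reaction type for MeMgBr in CH2Cl2 at low temperature. Reagent 6 transmetalates to the monovalent copper–diphosphine complex, and the resulting L*Cu–CH3 species (L* = Taniaphos) binds the alkene of 5 and adds oxidatively at the benzylic γ-carbon anti to the departing bromide, giving a σ-allyl complex of trivalent copper. Reductive elimination from this complex should be faster than its shift to the primary terminus, so the C3–CH3 bond forms at the benzylic carbon and a terminal vinyl group results. No ring is closed. The new stereocentre (R in 7, the later C3) is set by catalyst control, the ferrocenyl diphosphine distinguishing the two faces of the E alkene and the ligand antipode fixing the sense. Three selectivities are needed: branched over linear, one alkene face, and allylic over aryl bromide. The first two are secured by the bromide leaving group, CH2Cl2, −75 °C and slow addition of 6, which keep the ligand-bound pathway ahead of uncatalysed SN2 attack, and by the E geometry of 5; the third by the inertness of the aryl C–Br bond to MeMgBr and to the CuBr·SMe2-derived catalyst at this temperature. The MOM acetal is inert to 6, and the bromine on ring A tempers ionisation of the ortho-alkoxy cinnamyl bromide.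

Step 5
Reactants: 7 5-bromo-1-[(2R)-but-3-en-2-yl]-3-methoxy-2-(methoxymethoxy)benzene
Product: 9 (2S)-2-[5-bromo-3-methoxy-2-(methoxymethoxy)phenyl]propanal, via ozonide 8 (not isolated)
Conditions: O3, CH2Cl2, −78 °C (Sudan Red 7B end point); PPh3 (1.2 equiv), −78 → 0 °C; crude 9 used at once
Reagents that add atoms: ozone, [O-][O+]=O
Why: Ozonolysis (Criegee mechanism) of the only alkene, with PPh3 reducing the ozonide 8 below 0 °C. The dye marks the end point so that the electron-rich ring and the acetal C–H bonds are not exposed to excess ozone, and the α-aryl aldehyde is not chromatographed, to protect the stereocentre next to the carbonyl.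

Step 6
Reactants: 9 (2S)-2-[5-bromo-3-methoxy-2-(methoxymethoxy)phenyl]propanal; 10 4-bromo-1,2-dimethoxybenzene
Product: 12 (1RS,2S)-2-[5-bromo-3-methoxy-2-(methoxymethoxy)phenyl]-1-(3,4-dimethoxyphenyl)propan-1-ol, via 3,4-dimethoxyphenylmagnesium bromide 11 (not isolated)
Conditions: 10, Mg, I2 (cat.), THF, rt → 40 °C; 9 in THF added to 11 (2 equiv) at −78 °C; aq NH4Cl
Reagents that add atoms: none
Why: Grignard formation from the aryl bromide followed by 1,2-addition to the aldehyde; adding cold 9 to an excess of 11 at −78 °C should let addition outrun enolisation, so the stereocentre α to the carbonyl is kept. The Felkin–Anh preference favours the (1R,2S) epimer, but the carbinol configuration is immaterial because step 7 passes through a planar cation. The aryl bromide of 9 does not exchange with an arylmagnesium reagent.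

Step 7
Reactants: 12 (1RS,2S)-2-[5-bromo-3-methoxy-2-(methoxymethoxy)phenyl]-1-(3,4-dimethoxyphenyl)propan-1-ol
Product: 13 (2S,3S)-5-bromo-2-(3,4-dimethoxyphenyl)-7-methoxy-3-methyl-2,3-dihydro-1-benzofuran
Conditions: TFA/CH2Cl2 (1:10), 0 °C, short reaction time; aq NaHCO3
Reagents that add atoms: none
Why: Acid-mediated SN1 cycloetherification: TFA ionises the carbinol to a benzylic cation stabilised by the two methoxy groups of ring C, and the oxygen on C7a captures it in a 5-exo-trig closure, either as the MOM ether (the oxonium then sheds the methoxymethyl cation) or as the phenol once the acetal is cleaved. C2 is set here under substrate control: the aryl group avoids the C3 methyl in the closing transition state, and reversible ionisation of the O1–C2 bond funnels any cis isomer to the more stable trans ring, so both carbinol epimers of 12 should converge on (2S,3S)-13. A short time at 0 °C keeps proton loss from C3 of the cation, the one event that could erase that centre, behind ring closure.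

Step 8
Reactants: 13 (2S,3S)-5-bromo-2-(3,4-dimethoxyphenyl)-7-methoxy-3-methyl-2,3-dihydro-1-benzofuran; 14 (E)-3-(tert-butyldimethylsilyloxy)prop-1-enylboronic acid pinacol ester
Product: 15 tert-butyl-[(E)-3-[(2S,3S)-2-(3,4-dimethoxyphenyl)-7-methoxy-3-methyl-2,3-dihydro-1-benzofuran-5-yl]prop-2-enoxy]dimethylsilane
Conditions: PdCl2(dppf) (5 mol%), K2CO3 (3 equiv), 1,4-dioxane/H2O (4:1), 80 °C
Reagents that add atoms: none
Why: Suzuki–Miyaura coupling: oxidative addition of zerovalent palladium to the aryl bromide, base-assisted transmetalation of the alkenyl boronate and reductive elimination with retention of the E geometry. The benzylic ether stereocentres are not touched under basic conditions and the silyl ether survives aqueous carbonate.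

Step 9
Reactants: 15 tert-butyl-[(E)-3-[(2S,3S)-2-(3,4-dimethoxyphenyl)-7-methoxy-3-methyl-2,3-dihydro-1-benzofuran-5-yl]prop-2-enoxy]dimethylsilane
Product: 16 (E)-3-[(2S,3S)-2-(3,4-dimethoxyphenyl)-7-methoxy-3-methyl-2,3-dihydro-1-benzofuran-5-yl]prop-2-en-1-ol
Conditions: Bu4NF (1.2 equiv), THF, 0 °C → rt
Reagents that add atoms: none
Why: Fluoride-induced cleavage of the primary silyl ether, driven by Si–F bond formation. The neutral to basic medium leaves the acid-labile O1–C2 bond and the cinnamyl alcohol intact.

## Compound list

1 | 5-bromo-2-hydroxy-3-methoxybenzaldehyde | COc1cc(Br)cc(C=O)c1O | starting material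
2 | 5-bromo-3-methoxy-2-(methoxymethoxy)benzaldehyde | COCOc1c(OC)cc(Br)cc1C=O | intermediate
3 | vinylmagnesium bromide | C=C[Mg]Br | starting material
4 | (1RS)-1-[5-bromo-3-methoxy-2-(methoxymethoxy)phenyl]prop-2-en-1-ol | C=CC(O)c1cc(Br)cc(OC)c1OCOC | intermediate
5 | 5-bromo-1-[(E)-3-bromoprop-1-enyl]-3-methoxy-2-(methoxymethoxy)benzene | COCOc1c(OC)cc(Br)cc1/C=C/CBr | intermediate
6 | methylmagnesium bromide | C[Mg]Br | starting material
7 | 5-bromo-1-[(2R)-but-3-en-2-yl]-3-methoxy-2-(methoxymethoxy)benzene | C=C[C@@H](C)c1cc(Br)cc(OC)c1OCOC | intermediate
8 | 3-[(1S)-1-[5-bromo-3-methoxy-2-(methoxymethoxy)phenyl]ethyl]-1,2,4-trioxolane (ozonide, epimers at the ring carbon, formed in the flask) | O1COOC1[C@@H](C)c1cc(Br)cc(OC)c1OCOC | intermediate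
9 | (2S)-2-[5-bromo-3-methoxy-2-(methoxymethoxy)phenyl]propanal | O=C[C@@H](C)c1cc(Br)cc(OC)c1OCOC | intermediate
10 | 4-bromo-1,2-dimethoxybenzene | COc1ccc(Br)cc1OC | starting material
11 | 3,4-dimethoxyphenylmagnesium bromide (formed in the flask) | COc1ccc([Mg]Br)cc1OC | intermediate
12 | (1RS,2S)-2-[5-bromo-3-methoxy-2-(methoxymethoxy)phenyl]-1-(3,4-dimethoxyphenyl)propan-1-ol | COc1ccc(C(O)[C@@H](C)c2cc(Br)cc(OC)c2OCOC)cc1OC | intermediate
13 | (2S,3S)-5-bromo-2-(3,4-dimethoxyphenyl)-7-methoxy-3-methyl-2,3-dihydro-1-benzofuran | COc1ccc([C@H]2Oc3c(OC)cc(Br)cc3[C@@H]2C)cc1OC | intermediate
14 | (E)-3-(tert-butyldimethylsilyloxy)prop-1-enylboronic acid pinacol ester | CC(C)(C)[Si](C)(C)OC/C=C/B1OC(C)(C)C(C)(C)O1 | starting material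
15 | tert-butyl-[(E)-3-[(2S,3S)-2-(3,4-dimethoxyphenyl)-7-methoxy-3-methyl-2,3-dihydro-1-benzofuran-5-yl]prop-2-enoxy]dimethylsilane | COc1ccc([C@H]2Oc3c(OC)cc(/C=C/CO[Si](C)(C)C(C)(C)C)cc3[C@@H]2C)cc1OC | intermediate
16 | (E)-3-[(2S,3S)-2-(3,4-dimethoxyphenyl)-7-methoxy-3-methyl-2,3-dihydro-1-benzofuran-5-yl]prop-2-en-1-ol | COc1ccc([C@H]2Oc3c(OC)cc(/C=C/CO)cc3[C@@H]2C)cc1OC | target

## Step count and least certain steps

Total step count: 9. Longest linear sequence: 9 steps (1 → 16); 3, 6, 10 and 14 enter as purchased building blocks.

**Step 4 (key step).** The most likely failure is erosion of branch selectivity and enantioselectivity. The ortho MOM ether can chelate magnesium or copper close to the reacting alkene, and the electron-rich cinnamyl bromide is prone to uncatalysed or ion-pair substitution that gives linear and racemic material. Fallback: the allylic substitution is given up and 7 is made from 2. Wittig methylenation (Ph3PCH3Br, KOt-Bu, THF) gives 5-bromo-1-ethenyl-3-methoxy-2-(methoxymethoxy)benzene F1. Asymmetric hydrovinylation with ethylene ([Ni(allyl)Br]2, NaB[3,5-(CF3)2C6H3]4, a chiral phosphoramidite, CH2Cl2, −70 °C) then adds hydrogen and vinyl across the styrene in the Markovnikov sense. This sets out from 2 and comes back at 7, replacing steps 2 to 4.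

**Step 3.** The most likely failure is incomplete transposition together with partial loss or cyclisation of the MOM acetal. HBr is released next to an acid-labile acetal, and the carbinol oxygen sits where it can close a six-membered methylene acetal onto it. Fallback: from 2, Horner–Wadsworth–Emmons olefination with triethyl phosphonoacetate (NaH, THF) gives ethyl (E)-3-[5-bromo-3-methoxy-2-(methoxymethoxy)phenyl]prop-2-enoate F2. Reduction with i-Bu2AlH (CH2Cl2, −78 °C) gives (E)-3-[5-bromo-3-methoxy-2-(methoxymethoxy)phenyl]prop-2-en-1-ol F3. An Appel reaction (CBr4, PPh3, CH2Cl2, 0 °C) returns to the route at 5. This costs one more step, but every step is neutral or basic and the E geometry is fixed by the olefination.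

**Step 5.** The most likely failure is over-oxidation of ring A or of the acetal CH2 by ozone, because both are electron-rich and the end point is narrow. Fallback: from 7, dihydroxylation (OsO4 cat., N-methylmorpholine N-oxide, acetone/H2O) gives (3S)-3-[5-bromo-3-methoxy-2-(methoxymethoxy)phenyl]butane-1,2-diol F4 as a pair of C2 epimers. Glycol cleavage with NaIO4 on silica gel in CH2Cl2 at 0 °C then returns to the route at 9, which is filtered and used at once.

**Step 6.** The most likely failure is partial loss of configuration at the carbon next to the carbonyl, through enolisation of 9 by the basic arylmagnesium reagent or by the magnesium alkoxide being formed. Fallback: the Grignard reagent is replaced by a non-basic organocerium nucleophile. From 10, bromine–lithium exchange (n-BuLi, THF, −78 °C) gives (3,4-dimethoxyphenyl)lithium F5. Transmetalation with anhydrous CeCl3 gives dichloro(3,4-dimethoxyphenyl)cerium F6, which adds to 9 at −78 °C and returns to the route at 12.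

**Step 7.** The most likely failure is erosion of the C3 configuration by reversible proton loss from the C2 cation, together with alkylation of the electron-rich rings by the liberated methoxymethyl cation. Both follow from running deprotection and ionisation in one strongly acidic, non-nucleophilic medium. Fallback: the two events are separated. From 12, aqueous HCl in THF at room temperature removes the acetal while water returns any cation to the carbinol, giving (1RS,2S)-2-(5-bromo-2-hydroxy-3-methoxyphenyl)-1-(3,4-dimethoxyphenyl)propan-1-ol F7; any 13 already formed is carried along. Ring closure by intramolecular Mitsunobu etherification (PPh3, DIAD, THF, 0 °C) then returns to the route at 13. For the major (1R,2S) epimer this is a direct inversion to the trans ring under neutral conditions. The minor epimer is expected to close through the ion pair that ring C supports, and would be removed by chromatography of F7 if it does not converge.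

## Further compounds

F1 | step 4 | 5-bromo-1-ethenyl-3-methoxy-2-(methoxymethoxy)benzene | C=Cc1cc(Br)cc(OC)c1OCOC
F2 | step 3 | ethyl (E)-3-[5-bromo-3-methoxy-2-(methoxymethoxy)phenyl]prop-2-enoate | CCOC(=O)/C=C/c1cc(Br)cc(OC)c1OCOC
F3 | step 3 | (E)-3-[5-bromo-3-methoxy-2-(methoxymethoxy)phenyl]prop-2-en-1-ol | OC/C=C/c1cc(Br)cc(OC)c1OCOC
F4 | step 5 | (3S)-3-[5-bromo-3-methoxy-2-(methoxymethoxy)phenyl]butane-1,2-diol (C2 epimers) | OCC(O)[C@@H](C)c1cc(Br)cc(OC)c1OCOC
F5 | step 6 | (3,4-dimethoxyphenyl)lithium | [Li]c1ccc(OC)c(OC)c1
F6 | step 6 | dichloro(3,4-dimethoxyphenyl)cerium | Cl[Ce](Cl)c1ccc(OC)c(OC)c1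
F7 | step 7 | (1RS,2S)-2-(5-bromo-2-hydroxy-3-methoxyphenyl)-1-(3,4-dimethoxyphenyl)propan-1-ol | COc1ccc(C(O)[C@@H](C)c2cc(Br)cc(OC)c2O)cc1OC
A1 | alternative 1 | methyl (2S,3S)-2-(3,4-dimethoxyphenyl)-7-methoxy-3-methyl-2,3-dihydro-1-benzofuran-5-carboxylate | COc1ccc([C@H]2Oc3c(OC)cc(C(=O)OC)cc3[C@@H]2C)cc1OC
A2 | alternative 1 | methyl 4-iodo-3-methoxybenzoate | COC(=O)c1ccc(I)c(OC)c1
A3 | alternative 1 | (2R,3S)-2-(3,4-dimethoxyphenyl)-3-methyloxirane | C[C@@H]1O[C@@H]1c1ccc(OC)c(OC)c1
A4 | alternative 2 | (2S,3S)-5-bromo-2-(3,4-dimethoxyphenyl)-7-methoxy-3-methyl-2,3-dihydro-1-benzofuran | COc1ccc([C@H]2Oc3c(OC)cc(Br)cc3[C@@H]2C)cc1OC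
A5 | alternative 2 | 4-bromo-2-methoxy-6-[1-(4-methylphenyl)sulfonylethyl]phenol | Cc1ccc(cc1)S(=O)(=O)C(C)c1cc(Br)cc(OC)c1O
A6 | alternative 2 | 1-[(3,4-dimethoxyphenyl)methyl]-trans-2,5-dimethylthiolan-1-ium bromide (enantiomer as required; the SMILES omits its configuration) | CC1CCC(C)[S+]1Cc1ccc(OC)c(OC)c1.[Br-]
A7 | alternative 3 | methyl (2S,3S)-5-bromo-2-(3,4-dimethoxyphenyl)-7-methoxy-2,3-dihydro-1-benzofuran-3-carboxylate | COc1ccc([C@H]2Oc3c(OC)cc(Br)cc3[C@@H]2C(=O)OC)cc1OC
A8 | alternative 3 | (2S)-6-bromo-2-(3,4-dimethoxyphenyl)-8-methoxy-2,3-dihydrochromen-4-one | COc1ccc([C@H]2Oc3c(OC)cc(Br)cc3C(=O)C2)cc1OC
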